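**Retrosynthetic overview**

1. Quinone atoms: C1(=O), C2(OMe), C3(OMe), C4(=O), C5(chromanyl), C6(H). The two carbonyl oxygens come last: C1–O by Teuber oxidation of phenol 18, C4–O by hydroxylation of aryl chloride 17, whose chlorine on C4 is a placeholder.
2. Key disconnection: the six-membered carbocycle is cut at C6–C1 and at C2–C3 into a two-carbon unit (C1–C2, 1-methoxyvinyllithium from methyl vinyl ether 12) and a four-carbon unit (C3–C4–C5–C6, 2-chlorocyclobutenone 11, with C3 as carbonyl carbon and C6 as ring CH2). Forward: 1,2-addition (C2–C3), O-methylation, 4π opening of the four-membered ring, 6π closure (C6–C1), then dehydrogenation to the arene.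
3. Enabling feature: C2 and C3 are neighbours that both carry OMe, and C6 is the only hydrogen-bearing carbon of the quinone ring and lies next to C1. So C3 can enter as a ketone carbon whose oxygen simply becomes the ether oxygen, and C6 and C1 can enter as the two unsubstituted CH2 ends of a hexatriene.
4. 11 comes from terminal alkyne 7 by dichloroketene [2+2] cycloaddition, 1,3-chlorine shift and zinc reduction; 7 comes from alcohol 5 by oxidation and one-carbon homologation.
5. The stereocentre is set early by asymmetric hydrogenation of chromene 4 (from salicylaldehyde 1 and acrolein 2). Ring order: pyran ring (step 1), four-membered ring (step 6), six-membered carbocycle (step 8), its aromatisation (step 9), quinone (step 11).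

Key step: step 8

Assumption: the target SMILES corresponds to (S) at C3 of the chroman; every intermediate keeps this spatial arrangement, and the descriptor changes only in aldehyde 6, where the formyl group outranks C2.
Assumption: the P,N ligand is taken as whichever enantiomer delivers alcohol 5 with the needed configuration; the first hydrogenation shows the sense of induction.

**Step 1**
Reactants: 1 2-hydroxy-4,5-dimethoxybenzaldehyde; 2 acrolein
Product: 3 6,7-dimethoxy-2H-chromene-3-carbaldehyde
Conditions: K2CO3 (0.2 equiv), 1,4-dioxane, reflux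
Reagents that add atoms: none
Why: base-mediated oxa-Michael addition of the phenol to acrolein followed by intramolecular aldol condensation onto the aryl aldehyde (a domino oxa-Michael/aldol annulation well known for salicylaldehydes) should close the pyran ring and leave the conjugated aldehyde at C3.

**Step 2**
Reactants: 3 6,7-dimethoxy-2H-chromene-3-carbaldehyde
Product: 4 (6,7-dimethoxy-2H-chromen-3-yl)methanol
Conditions: NaBH4, CeCl3·7H2O, MeOH, 0 °C
Reagents that add atoms: none
Why: Luche reduction should reduce the enal 1,2 to the allylic alcohol without touching the styrene-type double bond.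

**Step 3**
Reactants: 4 (6,7-dimethoxy-2H-chromen-3-yl)methanol
Product: 5 [(3S)-6,7-dimethoxychroman-3-yl]methanol
Conditions: H2 (50 bar), [Ir(cod)(L)][B(3,5-(CF3)2C6H3)4] (1 mol %), CH2Cl2, rt; cod = 1,5-cyclooctadiene, L = 4-tert-butyl-2-[2-(diphenylphosphino)phenyl]-4,5-dihydrooxazole, using the enantiomer that gives (3S)-5
Reagents that add atoms: none
Why: iridium-catalysed asymmetric hydrogenation of a trisubstituted, aryl-conjugated allylic alcohol (the cyclic counterpart of the standard substrate (E)-2-methyl-3-phenylprop-2-en-1-ol) should add hydrogen to one face of the C3=C4 bond under control of the chiral P,N ligand and so set the only stereocentre, C3 of the chroman.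

**Step 4**
Reactants: 5 [(3S)-6,7-dimethoxychroman-3-yl]methanol
Product: 6 (3R)-6,7-dimethoxychroman-3-carbaldehyde
Conditions: Dess–Martin periodinane (1.2 equiv), CH2Cl2, 0 °C to rt; crude product used at once
Reagents that add atoms: none
Why: Dess–Martin oxidation runs under nearly neutral conditions at low temperature, so the enolisable β-aryloxy aldehyde should form without epimerisation or retro-oxa-Michael ring opening.

**Step 5**
Reactants: 6 (3R)-6,7-dimethoxychroman-3-carbaldehyde
Product: 7 (3S)-3-ethynyl-6,7-dimethoxychroman
Conditions: TMSCHN2, n-BuLi, THF, −78 °C; then 6, −78 °C to rt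
Reagents that add atoms: (trimethylsilyl)diazomethane, C[Si](C)(C)C=[N+]=[N-]
Why: Colvin rearrangement, in which the lithiated diazomethane adds to the aldehyde at −78 °C faster than it deprotonates it, and Peterson elimination, loss of N2 and a 1,2-hydrogen shift of the alkylidene carbene should give the terminal alkyne with the stereocentre unchanged.

**Step 6**
Reactants: 7 (3S)-3-ethynyl-6,7-dimethoxychroman; 8 trichloroacetyl chloride
Product: 9 4,4-dichloro-3-[(3S)-6,7-dimethoxychroman-3-yl]cyclobut-2-en-1-one
Conditions: zinc–copper couple Zn(Cu), Et2O–DME, rt, slow addition of 8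
Reagents that add atoms: none
Why: [2+2] cycloaddition of dichloroketene (from zinc dechlorination of 8) with a terminal alkyne, in which the ketene carbonyl carbon bonds to the terminal alkyne carbon, should give the 3-substituted 4,4-dichlorocyclobutenone, while DME binds ZnCl2 and protects the electron-rich arene.

**Step 7**
Reactants: 9 4,4-dichloro-3-[(3S)-6,7-dimethoxychroman-3-yl]cyclobut-2-en-1-one
Product: 11 2-chloro-3-[(3S)-6,7-dimethoxychroman-3-yl]cyclobut-2-en-1-one, via rearranged 2,4-dichlorocyclobutenone 10 (not isolated)
Conditions: ZnCl2 (0.2 equiv), Et2O, rt; then Zn dust, AcOH–EtOH, 0 °C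
Reagents that add atoms: none
Why: ZnCl2 should ionise one C–Cl bond to the oxocyclobutenyl cation and return chloride to the former CH carbon (the known 1,3-chlorine shift of 4,4-dichlorocyclobutenones), after which zinc in acetic acid reduces only the remaining sp3 (allylic, α-keto) C–Cl bond and leaves the vinylic chlorine on C2 as the placeholder for the later oxygen.

**Step 8**
Reactants: 11 2-chloro-3-[(3S)-6,7-dimethoxychroman-3-yl]cyclobut-2-en-1-one; 12 methyl vinyl ether
Product: 16 (3S)-3-(2-chloro-3,4-dimethoxycyclohexa-1,3-dien-1-yl)-6,7-dimethoxychroman, via lithium cyclobutenolate 13 (not isolated), via cyclobutenyl methyl ether 14 (not isolated), via chlorotriene 15 (not isolated)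
Conditions: 12, t-BuLi, THF, −65 to 0 °C; 11, −78 °C; MeOTf, −78 to −40 °C; then Et3N, PhMe, THF distilled off, 100 °C
Reagents that add atoms: methyl trifluoromethanesulfonate, COS(=O)(=O)C(F)(F)F
Why: Proposed new method: 1-methoxyvinyllithium should add 1,2 to the strained ketone of 11 (its β-carbon is fully substituted, so conjugate addition is blocked) and make the bond between the two carbons that end as C3–OMe and C2–OMe, and methyl triflate should cap the tertiary alkoxide 13 at −78 °C before oxyanion-accelerated ring opening sets in. On heating, the 3-methoxy-3-alkenylcyclobutene 14 should open by a conrotatory 4π electrocyclic reaction in which the methoxy group rotates outward (donor torquoselectivity) and so forces the methoxyvinyl group inward, which gives the (3Z)-triene 15. The two unsubstituted CH2 termini of 15 should then close the six-membered carbocycle by a thermal disrotatory 6π electrocyclisation, which makes the C6–C1 bond. The closest known reactions are the thermal ring expansions of 4-alkenylcyclobutenones (Moore rearrangement and related phenol syntheses) and the ring-opening and electrocyclisation cascades of alkenyllithium adducts of squarates; each single event is known, but their union on a 2-chlorocyclobutenone adduct held as its methyl ether has not been shown. No stereocentre is formed and the chroman centre lies outside the pericyclic array, so it is kept. The step needs 1,2-addition ahead of γ-deprotonation (secured by ring strain and low temperature) and the Z geometry of the central double bond (secured by the outward preference of the methoxy group).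

**Step 9**
Reactants: 16 (3S)-3-(2-chloro-3,4-dimethoxycyclohexa-1,3-dien-1-yl)-6,7-dimethoxychroman
Product: 17 (3S)-3-(2-chloro-3,4-dimethoxyphenyl)-6,7-dimethoxychroman
Conditions: DDQ (1.05 equiv), benzene, 5 °C
Reagents that add atoms: none
Why: dehydrogenation of the 1,3-cyclohexadiene by DDQ (hydride abstraction from the CH2–CH2 unit, then proton loss) should be fast at 5 °C, well below the temperature at which DDQ attacks the benzylic CH2 of the chroman.

**Step 10**
Reactants: 17 (3S)-3-(2-chloro-3,4-dimethoxyphenyl)-6,7-dimethoxychroman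
Product: 18 6-[(3S)-6,7-dimethoxychroman-3-yl]-2,3-dimethoxyphenol
Conditions: KOH (3 equiv), Pd2(dba)3 (2 mol %), tBuBrettPhos (8 mol %), 1,4-dioxane–H2O, 100 °C; then aq HCl to pH 5
Reagents that add atoms: potassium hydroxide, [K+].[OH-]
Why: palladium-catalysed hydroxylation of an aryl chloride with KOH (a Buchwald–Hartwig-type C–O coupling), in which the bulky biarylphosphine allows oxidative addition into the hindered, electron-rich C–Cl bond and C–O reductive elimination, while the stereocentre is not acidic under these conditions.

**Step 11**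
Reactants: 18 6-[(3S)-6,7-dimethoxychroman-3-yl]-2,3-dimethoxyphenol
Product: 19 target
Conditions: (KSO3)2NO (2.2 equiv), KH2PO4 buffer, acetone–H2O, rt
Reagents that add atoms: dipotassium nitrosodisulfonate, [K+].[K+].[O]N(S(=O)(=O)[O-])S(=O)(=O)[O-]
Why: Teuber oxidation, in which the nitroxide converts the phenol into the phenoxyl radical, a second equivalent adds at the free para position and loss of imidodisulfonate gives the para-quinone, while aryl ethers are inert and the neutral buffer protects the base-sensitive stereocentre next to the quinone.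

**Compound list**

1 | 2-hydroxy-4,5-dimethoxybenzaldehyde | O=Cc1cc(OC)c(OC)cc1O | starting material
2 | acrolein | C=CC=O | starting material
3 | 6,7-dimethoxy-2H-chromene-3-carbaldehyde | O=CC1=Cc2cc(OC)c(OC)cc2OC1 | intermediate
4 | (6,7-dimethoxy-2H-chromen-3-yl)methanol | OCC1=Cc2cc(OC)c(OC)cc2OC1 | intermediate
5 | [(3S)-6,7-dimethoxychroman-3-yl]methanol | OC[C@H]1COc2cc(OC)c(OC)cc2C1 | intermediate
6 | (3R)-6,7-dimethoxychroman-3-carbaldehyde | O=C[C@H]1COc2cc(OC)c(OC)cc2C1 | intermediate
7 | (3S)-3-ethynyl-6,7-dimethoxychroman | C#C[C@H]1COc2cc(OC)c(OC)cc2C1 | intermediate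
8 | trichloroacetyl chloride | ClC(=O)C(Cl)(Cl)Cl | starting material
9 | 4,4-dichloro-3-[(3S)-6,7-dimethoxychroman-3-yl]cyclobut-2-en-1-one | O=C1C=C([C@H]2COc3cc(OC)c(OC)cc3C2)C1(Cl)Cl | intermediate
10 | 2,4-dichloro-3-[(3S)-6,7-dimethoxychroman-3-yl]cyclobut-2-en-1-one (both epimers at C4 of the four-membered ring) | O=C1C(Cl)=C([C@H]2COc3cc(OC)c(OC)cc3C2)C1Cl | intermediate
11 | 2-chloro-3-[(3S)-6,7-dimethoxychroman-3-yl]cyclobut-2-en-1-one | O=C1CC([C@H]2COc3cc(OC)c(OC)cc3C2)=C1Cl | intermediate
12 | methyl vinyl ether | C=COC | starting material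
13 | lithium 2-chloro-3-[(3S)-6,7-dimethoxychroman-3-yl]-1-(1-methoxyvinyl)cyclobut-2-en-1-olate (both epimers at C1) | [Li]OC1(C(=C)OC)CC([C@H]2COc3cc(OC)c(OC)cc3C2)=C1Cl | intermediate
14 | (3S)-3-[2-chloro-3-methoxy-3-(1-methoxyvinyl)cyclobut-1-en-1-yl]-6,7-dimethoxychroman | COC(=C)C1(OC)CC([C@H]2COc3cc(OC)c(OC)cc3C2)=C1Cl | intermediate
15 | (3S)-3-[(3Z)-3-chloro-4,5-dimethoxyhexa-1,3,5-trien-2-yl]-6,7-dimethoxychroman | C=C([C@H]2COc3cc(OC)c(OC)cc3C2)/C(Cl)=C(OC)\C(OC)=C | intermediate
16 | (3S)-3-(2-chloro-3,4-dimethoxycyclohexa-1,3-dien-1-yl)-6,7-dimethoxychroman | COC1=C(OC)C(Cl)=C([C@H]2COc3cc(OC)c(OC)cc3C2)CC1 | intermediate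
17 | (3S)-3-(2-chloro-3,4-dimethoxyphenyl)-6,7-dimethoxychroman | COc1ccc([C@H]2COc3cc(OC)c(OC)cc3C2)c(Cl)c1OC | intermediate
18 | 6-[(3S)-6,7-dimethoxychroman-3-yl]-2,3-dimethoxyphenol | COc1ccc([C@H]2COc3cc(OC)c(OC)cc3C2)c(O)c1OC | intermediate
19 | 5-[(3S)-6,7-dimethoxychroman-3-yl]-2,3-dimethoxycyclohexa-2,5-diene-1,4-dione | COC1=C(OC)C(=O)C([C@H]2COc3cc(OC)c(OC)cc3C2)=CC1=O | target

**Step count and risks**

Total step count: 11. Longest linear sequence: 11 steps (1 to 19); the route is linear.

Step 8. The lithium cyclobutenolate may open its ring before it is methylated, so that the enolate formed after closure is methylated on carbon. The methoxyvinyl group may also rotate outward in the ring opening, which gives a triene that cannot close, and the vinyllithium may deprotonate the γ-position and erode the stereocentre. The fallback uses known chemistry (Moore rearrangement), sets out from 7 and comes back at 19. Alkyne 7 is deprotonated with n-BuLi (THF, −78 °C) to the lithium acetylide F1 and added to dimethyl squarate (3,4-dimethoxycyclobut-3-ene-1,2-dione). The lithium alkoxide adduct F2 is quenched with aqueous NH4Cl to the hydroxycyclobutenone F3. Heating F3 in p-xylene (138 °C) should give 19 directly by ring opening to the alkynylketene, closure to the diradical and hydrogen transfer. This replaces steps 6 to 11 and gives up the cyclobutenone ring expansion.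

Step 7. The 1,3-shift of chloride may stay incomplete, so that zinc strips both chlorine atoms from unrearranged 9; the oxocyclobutenyl cation may also be captured by the electron-rich chroman ring (intramolecular Friedel–Crafts alkylation). The fallback does without the chlorine placeholder, sets out from 9 and comes back at 19. Reduction of 9 with Zn dust, TMEDA and AcOH in EtOH (TMEDA binds ZnCl2 and suppresses the chlorine shift) should give the chlorine-free cyclobutenone F4. Under the conditions of step 8, F4 should pass through the lithium alkoxide F5, the methyl ether F6 and the (3E)-triene F7 to the cyclohexadiene F8. DDQ as in step 9 should then give the 3,4-dimethoxyphenyl chroman F9. The missing oxygen is brought in by sterically controlled C–H borylation ([Ir(OMe)(cod)]2, 4,4′-di-tert-butyl-2,2′-bipyridine, B2pin2, THF, 80 °C). On the new ring the C–H that lies next to OMe alone is the least hindered: the second is flanked by OMe and the chromanyl group, the third lies next to the branched chromanyl group, and both C–H bonds of the chroman benzo ring have two ortho substituents. This should give the pinacol boronate F10. Oxidation (NaBO3·4H2O, THF–H2O) should give the phenol F11, an isomer of 18 whose free para position is the other future carbonyl carbon. The conditions of step 11 should then convert F11 into 19.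

Step 10. Oxidative addition into the C–Cl bond, which is flanked by OMe and the secondary alkyl group on an electron-rich ring, may be too slow, so that hydrodechlorination or diaryl ether formation takes over. The fallback avoids palladium, sets out from 17 and comes back at 18. Reductive lithiation of 17 with lithium 4,4′-di-tert-butylbiphenylide (THF, −78 °C) should give the aryllithium F12. Trapping with B(OMe)3 gives the lithium aryltrimethoxyborate F13, which is oxidised in the same flask with NaOH and H2O2 to 18.

**Further compounds**

F1 | step 8 | lithium [(3S)-6,7-dimethoxychroman-3-yl]acetylide | [Li]C#C[C@H]1COc2cc(OC)c(OC)cc2C1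
F2 | step 8 | lithium 1-{[(3S)-6,7-dimethoxychroman-3-yl]ethynyl}-2,3-dimethoxy-4-oxocyclobut-2-en-1-olate | [Li]OC1(C#C[C@H]2COc3cc(OC)c(OC)cc3C2)C(OC)=C(OC)C1=O
F3 | step 8 | 4-hydroxy-2,3-dimethoxy-4-{[(3S)-6,7-dimethoxychroman-3-yl]ethynyl}cyclobut-2-en-1-one | COC1=C(OC)C(O)(C#C[C@H]2COc3cc(OC)c(OC)cc3C2)C1=O
F4 | step 7 | 3-[(3S)-6,7-dimethoxychroman-3-yl]cyclobut-2-en-1-one | O=C1C=C([C@H]2COc3cc(OC)c(OC)cc3C2)C1
F5 | step 7 | lithium 3-[(3S)-6,7-dimethoxychroman-3-yl]-1-(1-methoxyvinyl)cyclobut-2-en-1-olate | [Li]OC1(C(=C)OC)C=C([C@H]2COc3cc(OC)c(OC)cc3C2)C1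
F6 | step 7 | (3S)-3-[3-methoxy-3-(1-methoxyvinyl)cyclobut-1-en-1-yl]-6,7-dimethoxychroman | COC(=C)C1(OC)C=C([C@H]2COc3cc(OC)c(OC)cc3C2)C1
F7 | step 7 | (3S)-3-[(3E)-4,5-dimethoxyhexa-1,3,5-trien-2-yl]-6,7-dimethoxychroman | C=C([C@H]2COc3cc(OC)c(OC)cc3C2)/C=C(OC)\C(OC)=C
F8 | step 7 | (3S)-3-(3,4-dimethoxycyclohexa-1,3-dien-1-yl)-6,7-dimethoxychroman | COC1=C(OC)C=C([C@H]2COc3cc(OC)c(OC)cc3C2)CC1
F9 | step 7 | (3S)-3-(3,4-dimethoxyphenyl)-6,7-dimethoxychroman | COc1ccc([C@H]2COc3cc(OC)c(OC)cc3C2)cc1OC
F10 | step 7 | 2-{5-[(3S)-6,7-dimethoxychroman-3-yl]-2,3-dimethoxyphenyl}-4,4,5,5-tetramethyl-1,3,2-dioxaborolane | COc1c(B2OC(C)(C)C(C)(C)O2)cc([C@H]3COc4cc(OC)c(OC)cc4C3)cc1OC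
F11 | step 7 | 5-[(3S)-6,7-dimethoxychroman-3-yl]-2,3-dimethoxyphenol | COc1c(O)cc([C@H]2COc3cc(OC)c(OC)cc3C2)cc1OC
F12 | step 10 | {6-[(3S)-6,7-dimethoxychroman-3-yl]-2,3-dimethoxyphenyl}lithium | COc1ccc([C@H]2COc3cc(OC)c(OC)cc3C2)c([Li])c1OC
F13 | step 10 | lithium {6-[(3S)-6,7-dimethoxychroman-3-yl]-2,3-dimethoxyphenyl}trimethoxyborate | [Li+].COc1ccc([C@H]2COc3cc(OC)c(OC)cc3C2)c([B-](OC)(OC)OC)c1OC
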